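The meeting had 4 questions before it: how much target the spring flask holds at the time asked, how much it holds after two of the options, and which option adds most.

| flask | solid substrate | partner | temperature | remark | time |
|---|---|---|---|---|---|
| spring | 0.80 M | 1.3 equiv | 5 °C | the very flask that is asked about, followed so far |  |
| midnight | 0.80 M | 2.6 equiv | 5 °C | run made earlier |  |
| flask | 0.80 M | 1.30 equiv | 5 °C |  | 30 h |

- spring (time / h: target / %): 2.00: 24.7; 3.00: 34.0; 5.00: 56.6; 8.00: 75.6; 15.0: 73.9; 25.0: 76.2
- midnight (time / h: target / %): 1.00: 13.5; 2.00: 27.8; 3.00: 42.0; 4.00: 54.0; 5.00: 69.3; 6.00: 77.0

(readings scatter by 1 percentage point)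

- Saturday's: change nothing and wait 15 h more
- Monday's: at 30 h add partner, 50.0% of the amount charged, then wait 15 h
- Friday's: at 30 h raise the temperature by 10 K, then wait 15 h
- Thursday's: at 30 h take out 90% of the target then present, then wait 15 h

- as a solid, counted per litre of solution: solid substrate
- target taken out counts as made
- at the start none of the solid substrate is in solution
- the earlier runs do not show what temperature does; that part of a forecast is a guess
- additions bring no volume worth counting

* target, in percent of the solid substrate first charged, at 30 h
* which option adds most target ("none" when 2 percentage points or less is all one gets) (Saturday's / Monday's / Friday's / Thursday's / none)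
* target present, with what was taken out counted in, in percent of the solid substrate first charged, after Saturday's
* target present, with what was taken out counted in, in percent of the solid substrate first charged, after Monday's

The chemist of the spring flask reported that its target stopped climbing: the readings from 8.00 h onward average 75.2%. The chemist of the midnight flask answered that twice the partner had quickened the climb, with 69.3% at 5.00 h against 56.6% in the spring flask. But the midnight flask's last reading, 77.0%, stood 1.8 percentage points above that mean on a scatter of 1 point. The meeting did not take the ceiling as moved.

I proposed leaving the large stream alone and reckoning the correction: the loss ratio, solid substrate lost per unit of target made, 0.329, an overall selectivity factor turned upside down. If one partner goes into each target, the spring flask keeps 0.548 equiv of partner in hand. So I looked for no gain from Monday's. A flat stretch of 17.0 h reads as a feed that has ended and shows no target going back, so I expected nothing from waiting or from Thursday's. Friday's was a guess. I put 75.2% on now, on Saturday's and on Monday's, and named no best option.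

The forecast, a little above me on Monday's, gave 75.2%, 75.2%, 75.8% and none, holding that “Waiting, adding partner or removing target should then add almost nothing”.

The flask gives 75.0% at 30 h, 75.0% after Saturday's, 75.0% after Monday's, and best option none.

    2 dissolved substrate → side product (k = 5.77 × 10⁻⁵ M⁻¹ s⁻¹, Ea = 67.0 kJ mol⁻¹)
    2 solid substrate → self-condensation product (k = 2.75 × 10⁻⁵ M⁻¹ s⁻¹, Ea = 58.0 kJ mol⁻¹)
    solid substrate ⇌ dissolved substrate, rate k3*(cs3 - [dissolved substrate]) while solid is left; crystals form when [dissolved substrate] > cs3 (solubility = 0.0990 M, k = 3.64 × 10⁻⁴ s⁻¹)
    dissolved substrate + partner → target (k = 0.00133 M⁻¹ s⁻¹, Ea = 57.0 kJ mol⁻¹)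
    partner → decomposition product (k = 7.38 × 10⁻⁷ s⁻¹, Ea = 93.0 kJ mol⁻¹)
    (constants at 5 °C)

At 30.0 h the spring flask holds 0% of solid substrate, and its self-condensation product stands to its target as 0.331. Without self-condensation the same run reaches 99.5%; without the low solubility it reaches 95.5%: the two act together, solid substrate condensing while it dissolves slowly.

A second flask follows the same recipe with 1.4 M of solid substrate. The loss step goes with [solid substrate] squared and the dissolving does not, so my reckoning multiplies the loss ratio by 3.06 to 1.01, which means 49.8% target. The computed second flask gives 57.7%: the direction holds, but a correction of that size is no longer small.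

Readings and results are calculated from invented constants, noise included.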